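**Retrosynthetic overview**

1. Target 17 ⇐ alkynyl isoflavone 16 (H2 over Pd/C saturates the alkyne and removes four O-benzyl groups) ⇐ bromoisoflavone 14 + alkynol 15 (Sonogashira coupling at C6–Br).
2. 14 ⇐ acrylic acid 12 by disconnection of C4–C4a: an intramolecular Friedel–Crafts acylation closes ring C, the only ring formed; rings A and B come from the starting materials.
3. Feature used: ring A is a phloroglucinol (O1 on C8a, oxygens on C5 and C7). In phenol 6 the future C4a and C8 are the two equivalent carbons ortho to the hydroxyl (mirror plane through O1, C6 and Br), so closure can only place bromine, and later the hydroxyisopentyl chain, at C6.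
4. 12 ⇐ phenol 6 + enol tosylate 10 (vinylic substitution, then saponification); 10 ⇐ 2,4-dihydroxyphenylacetic acid 7 (benzylation, formylation, tosylation).
5. 6 ⇐ 2-bromoresorcinol 1 (silylation, sterically directed C–H borylation para to Br, silyl-to-benzyl exchange, oxidation); bromine sits between the two oxygens from the outset, so no regioselective bromination of a phloroglucinol ether is needed.

Key step: step 10

Remark: compounds 9–13 are drawn as Z isomers (oxygen substituent cis to the carboxyl group). Any E isomer formed alongside is carried forward, because the geometry equilibrates under the conditions of step 10. The target has no stereocentre.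

**Route**

Step 1
Reactants: 1 2-bromobenzene-1,3-diol (2-bromoresorcinol)
Product: 2 2-bromo-1,3-bis(tert-butyldimethylsilyloxy)benzene
Conditions: TBSCl (2.3 equiv), imidazole, DMF, rt
Reagents that add atoms: tert-butyldimethylsilyl chloride, CC(C)(C)[Si](C)(C)Cl
Why: Imidazole-promoted silyl ether formation masks both acidic OH groups, which would otherwise consume the boron reagent, and makes both positions ortho to oxygen sterically inaccessible for the next step.

Step 2
Reactants: 2 2-bromo-1,3-bis(tert-butyldimethylsilyloxy)benzene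
Product: 3 2-[4-bromo-3,5-bis(tert-butyldimethylsilyloxy)phenyl]-4,4,5,5-tetramethyl-1,3,2-dioxaborolane
Conditions: B2pin2 (1.0 equiv), [Ir(OMe)(cod)]2 (1.5 mol %), 4,4'-di-tert-butyl-2,2'-bipyridine (3 mol %), THF, 80 °C
Reagents that add atoms: bis(pinacolato)diboron, CC1(C)OB(OC1(C)C)B1OC(C)(C)C(C)(C)O1
Why: Iridium-catalysed aromatic C–H borylation is governed by sterics, and C5–H is the only ring C–H without an ortho substituent, so boron should enter para to bromine; aryl bromides are tolerated.

Step 3
Reactants: 3 2-[4-bromo-3,5-bis(tert-butyldimethylsilyloxy)phenyl]-4,4,5,5-tetramethyl-1,3,2-dioxaborolane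
Product: 5 2-[3,5-bis(benzyloxy)-4-bromophenyl]-4,4,5,5-tetramethyl-1,3,2-dioxaborolane, via dicesium bis-phenoxide 4 (not isolated)
Conditions: CsF (3 equiv), BnBr (2.5 equiv), DMF, rt
Reagents that add atoms: benzyl bromide, BrCc1ccccc1
Why: Fluoride cleaves the aryl silyl ethers to phenoxides that undergo Williamson benzylation in the same flask, while a pinacol boronate should be inert to CsF at rt in the absence of a transition metal.

Step 4
Reactants: 5 2-[3,5-bis(benzyloxy)-4-bromophenyl]-4,4,5,5-tetramethyl-1,3,2-dioxaborolane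
Product: 6 3,5-bis(benzyloxy)-4-bromophenol
Conditions: 30% aq H2O2, NaOH, THF/H2O, 0 °C; then aq HCl
Reagents that add atoms: hydrogen peroxide, OO
Why: Oxidation of an arylboronate by basic hydrogen peroxide (aryl migration from boron to oxygen, then hydrolysis) replaces boron by OH at the same carbon, giving the mirror-symmetric phenol with bromine para to the hydroxyl.

Step 5
Reactants: 7 2-(2,4-dihydroxyphenyl)acetic acid
Product: 8 benzyl 2-[2,4-bis(benzyloxy)phenyl]acetate
Conditions: BnBr (3.5 equiv), K2CO3, DMF, 60 °C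
Reagents that add atoms: benzyl bromide, BrCc1ccccc1
Why: Williamson O-alkylation of both phenols and the carboxylate in one operation; K2CO3 is too weak to deprotonate the arylacetate CH2, so C-benzylation is not expected.

Step 6
Reactants: 8 benzyl 2-[2,4-bis(benzyloxy)phenyl]acetate
Product: 9 benzyl (Z)-2-[2,4-bis(benzyloxy)phenyl]-3-hydroxyacrylate (enol form of the α-formyl ester)
Conditions: NaH (2 equiv), benzyl formate (3 equiv), THF, 0 °C to rt; then aq HCl
Reagents that add atoms: benzyl formate, O=COCc1ccccc1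
Why: Crossed Claisen condensation with a non-enolisable formate; benzyl formate matches the ester so alkoxide exchange cannot scramble it, and deprotonation of the product to its chelated sodium enolate drives the equilibrium.

Step 7
Reactants: 9 benzyl (Z)-2-[2,4-bis(benzyloxy)phenyl]-3-hydroxyacrylate
Product: 10 benzyl (Z)-2-[2,4-bis(benzyloxy)phenyl]-3-(tosyloxy)acrylate
Conditions: TsCl (1.5 equiv), N-methylimidazole (1.5 equiv), LiOH (1.5 equiv), MeCN, 0 °C
Reagents that add atoms: p-toluenesulfonyl chloride, Cc1ccc(cc1)S(Cl)(=O)=O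
Why: O-sulfonylation of the enolate by the N-sulfonylimidazolium formed from TsCl and N-methylimidazole; lithium chelation between the enolate and ester oxygens should give mainly the Z enol tosylate.

Step 8
Reactants: 6 3,5-bis(benzyloxy)-4-bromophenol; 10 benzyl (Z)-2-[2,4-bis(benzyloxy)phenyl]-3-(tosyloxy)acrylate
Product: 11 benzyl (Z)-3-[3,5-bis(benzyloxy)-4-bromophenoxy]-2-[2,4-bis(benzyloxy)phenyl]acrylate
Conditions: K2CO3 (1.5 equiv), DMF, 0 °C to rt
Reagents that add atoms: none
Why: Nucleophilic vinylic substitution by addition–elimination: the phenoxide adds to the unsubstituted β-carbon of the acrylate and the resulting ester enolate expels tosylate, normally with retention of geometry.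

Step 9
Reactants: 11 benzyl (Z)-3-[3,5-bis(benzyloxy)-4-bromophenoxy]-2-[2,4-bis(benzyloxy)phenyl]acrylate
Product: 12 (Z)-3-[3,5-bis(benzyloxy)-4-bromophenoxy]-2-[2,4-bis(benzyloxy)phenyl]acrylic acid
Conditions: LiOH·H2O (3 equiv), THF/H2O, rt; then 1 M HCl, 0 °C
Reagents that add atoms: lithium hydroxide, [Li+].[OH-]
Why: Saponification by acyl–oxygen cleavage of the benzyl ester; the aryl benzyl ethers and the aryl bromide are inert to LiOH, and attack at the ester carbonyl should outpace conjugate addition to the donor-stabilised β-carbon.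

Step 10
Reactants: 12 (Z)-3-[3,5-bis(benzyloxy)-4-bromophenoxy]-2-[2,4-bis(benzyloxy)phenyl]acrylic acid
Product: 14 5,7-bis(benzyloxy)-3-[2,4-bis(benzyloxy)phenyl]-6-bromo-4H-chromen-4-one, via mixed trifluoroacetic anhydride 13 (not isolated)
Conditions: TFAA (3 equiv), CH2Cl2, 0 °C to rt
Reagents that add atoms: none
Why: TFAA converts acid 12 into the mixed anhydride 13, whose acyl carbon (as such or as the derived acylium ion) attacks the ring-A carbon ortho to the ether oxygen, and loss of a proton rearomatises ring A to give the 4-pyranone. The closest known reaction is the cyclodehydration of 3-aryloxyacrylic acids to chromones, an intramolecular Friedel–Crafts acylation. Ring C closes in a six-membered mode, 6-exo-trig at the acyl carbon, onto a carbon activated by an ortho and a para benzyloxy group in addition to the ether oxygen; no stereocentre is formed. The step needs site selectivity between C4a and C8, which is secured because C2 and C6 of the phenoxy ring are equivalent, so either closure places bromine at C6. It also needs the Z geometry of the acrylate, which should be supplied continuously because the push–pull double bond, whose acylium form has ketene–oxocarbenium character, rotates under the acidic conditions so that any E isomer drains through the Z isomer. Ring B cannot compete, since attack by its carbons would close a four-membered ring.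

Step 11
Reactants: 14 5,7-bis(benzyloxy)-3-[2,4-bis(benzyloxy)phenyl]-6-bromo-4H-chromen-4-one; 15 2-methylbut-3-yn-2-ol
Product: 16 5,7-bis(benzyloxy)-3-[2,4-bis(benzyloxy)phenyl]-6-(3-hydroxy-3-methylbut-1-yn-1-yl)-4H-chromen-4-one
Conditions: 15 (3 equiv), PdCl2(MeCN)2 (3 mol %), XPhos (9 mol %), Cs2CO3 (2.5 equiv), MeCN, 80 °C
Reagents that add atoms: none
Why: Copper-free Sonogashira coupling; the bulky electron-rich biarylphosphine should promote oxidative addition of zerovalent palladium into the bromide flanked by two benzyloxy groups, and a carbonate base avoids amine attack at C2 of the chromone.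

Step 12
Reactants: 16 5,7-bis(benzyloxy)-3-[2,4-bis(benzyloxy)phenyl]-6-(3-hydroxy-3-methylbut-1-yn-1-yl)-4H-chromen-4-one
Product: 17 5,7-dihydroxy-3-(2,4-dihydroxyphenyl)-6-(3-hydroxy-3-methylbutyl)-4H-chromen-4-one (target)
Conditions: H2 (1 atm), 10% Pd/C, THF/MeOH, rt
Reagents that add atoms: none
Why: Heterogeneous catalytic hydrogenation saturates the alkyne and hydrogenolyses the four benzyl ethers in one operation, while the tertiary alcohol and the C2=C3 bond of the chromone (a vinylogous ester) should survive at 1 atm if the reaction is stopped at the calculated uptake.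

**Compound list**

1 | 2-bromobenzene-1,3-diol (2-bromoresorcinol) | Oc1cccc(O)c1Br | starting material
2 | 2-bromo-1,3-bis(tert-butyldimethylsilyloxy)benzene | CC(C)(C)[Si](C)(C)Oc1cccc(O[Si](C)(C)C(C)(C)C)c1Br | intermediate
3 | 2-[4-bromo-3,5-bis(tert-butyldimethylsilyloxy)phenyl]-4,4,5,5-tetramethyl-1,3,2-dioxaborolane | CC(C)(C)[Si](C)(C)Oc1cc(B2OC(C)(C)C(C)(C)O2)cc(O[Si](C)(C)C(C)(C)C)c1Br | intermediate
4 | dicesium 2-bromo-5-(4,4,5,5-tetramethyl-1,3,2-dioxaborolan-2-yl)benzene-1,3-diolate (not isolated) | CC1(C)OB(c2cc([O-])c(Br)c([O-])c2)OC1(C)C.[Cs+].[Cs+] | intermediate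
5 | 2-[3,5-bis(benzyloxy)-4-bromophenyl]-4,4,5,5-tetramethyl-1,3,2-dioxaborolane | CC1(C)OB(c2cc(OCc3ccccc3)c(Br)c(OCc3ccccc3)c2)OC1(C)C | intermediate
6 | 3,5-bis(benzyloxy)-4-bromophenol | Oc1cc(OCc2ccccc2)c(Br)c(OCc2ccccc2)c1 | intermediate
7 | 2-(2,4-dihydroxyphenyl)acetic acid | OC(=O)Cc1ccc(O)cc1O | starting material
8 | benzyl 2-[2,4-bis(benzyloxy)phenyl]acetate | O=C(Cc1ccc(OCc2ccccc2)cc1OCc1ccccc1)OCc1ccccc1 | intermediate
9 | benzyl (Z)-2-[2,4-bis(benzyloxy)phenyl]-3-hydroxyacrylate | O/C=C(/c1ccc(OCc2ccccc2)cc1OCc1ccccc1)C(=O)OCc1ccccc1 | intermediate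
10 | benzyl (Z)-2-[2,4-bis(benzyloxy)phenyl]-3-(tosyloxy)acrylate | Cc1ccc(cc1)S(=O)(=O)O/C=C(/c1ccc(OCc2ccccc2)cc1OCc1ccccc1)C(=O)OCc1ccccc1 | intermediate
11 | benzyl (Z)-3-[3,5-bis(benzyloxy)-4-bromophenoxy]-2-[2,4-bis(benzyloxy)phenyl]acrylate | O=C(OCc1ccccc1)/C(=C\Oc1cc(OCc2ccccc2)c(Br)c(OCc2ccccc2)c1)c1ccc(OCc2ccccc2)cc1OCc1ccccc1 | intermediate
12 | (Z)-3-[3,5-bis(benzyloxy)-4-bromophenoxy]-2-[2,4-bis(benzyloxy)phenyl]acrylic acid | OC(=O)/C(=C\Oc1cc(OCc2ccccc2)c(Br)c(OCc2ccccc2)c1)c1ccc(OCc2ccccc2)cc1OCc1ccccc1 | intermediate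
13 | (Z)-3-[3,5-bis(benzyloxy)-4-bromophenoxy]-2-[2,4-bis(benzyloxy)phenyl]acrylic trifluoroacetic anhydride (not isolated) | FC(F)(F)C(=O)OC(=O)/C(=C\Oc1cc(OCc2ccccc2)c(Br)c(OCc2ccccc2)c1)c1ccc(OCc2ccccc2)cc1OCc1ccccc1 | intermediate
14 | 5,7-bis(benzyloxy)-3-[2,4-bis(benzyloxy)phenyl]-6-bromo-4H-chromen-4-one | Brc1c(OCc2ccccc2)cc2occ(-c3ccc(OCc4ccccc4)cc3OCc3ccccc3)c(=O)c2c1OCc1ccccc1 | intermediate
15 | 2-methylbut-3-yn-2-ol | CC(C)(O)C#C | starting material
16 | 5,7-bis(benzyloxy)-3-[2,4-bis(benzyloxy)phenyl]-6-(3-hydroxy-3-methylbut-1-yn-1-yl)-4H-chromen-4-one | CC(C)(O)C#Cc1c(OCc2ccccc2)cc2occ(-c3ccc(OCc4ccccc4)cc3OCc3ccccc3)c(=O)c2c1OCc1ccccc1 | intermediate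
17 | 5,7-dihydroxy-3-(2,4-dihydroxyphenyl)-6-(3-hydroxy-3-methylbutyl)-4H-chromen-4-one | CC(C)(O)CCc1c(O)cc2occ(-c3ccc(O)cc3O)c(=O)c2c1O | target

**Step count and risks**

Total step count: 12. Longest linear sequence: 9 steps (steps 1–4 and 8–12, from 2-bromoresorcinol).

Steps most likely to fail:

1. Step 10 (ring closure). The acyl species may reach the reactive Z geometry too slowly. Then attack of the 2'-benzyloxy oxygen on the activated acyl group (debenzylative lactonisation to a benzofuran-2-one) or acid-induced loss of benzyl groups could overtake C-acylation. The fallback sets out from phenol 6 and returns at 14; it closes ring C at O1–C2 without acid and adds ring B last.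
   - Ortho-formylation of 6 (MgCl2, Et3N, paraformaldehyde, MeCN, reflux; the two ortho positions are again equivalent) should give 2,4-bis(benzyloxy)-3-bromo-6-hydroxybenzaldehyde F1.
   - Addition of MeMgBr (THF, 0 °C) should give racemic 1-[2,4-bis(benzyloxy)-3-bromo-6-hydroxyphenyl]ethan-1-ol F2.
   - Oxidation with MnO2 (CH2Cl2, rt) should give 1-[2,4-bis(benzyloxy)-3-bromo-6-hydroxyphenyl]ethan-1-one F3.
   - Condensation with N,N-dimethylformamide dimethyl acetal (toluene, 90 °C) should give (E)-1-[2,4-bis(benzyloxy)-3-bromo-6-hydroxyphenyl]-3-(dimethylamino)prop-2-en-1-one F4.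
   - Iodine (CHCl3, rt) should cyclise F4 with loss of dimethylamine to 5,7-bis(benzyloxy)-6-bromo-3-iodo-4H-chromen-4-one F5.
   - Suzuki–Miyaura coupling of F5 with 2,4-bis(benzyloxy)phenylboronic acid (Pd(PPh3)4, Na2CO3, DME/H2O, 60 °C), selective for the vinylic iodide over the hindered aryl bromide, should give 14.

2. Step 11 (Sonogashira coupling). Oxidative addition into the electron-rich C6–Br bond between two benzyloxy groups may be slow, so that alkyne oligomerisation or base-induced loss of acetone from the alkynol consumes the coupling partner. The fallback sets out from 14 and returns at target 17, using an alkylborane that tolerates prolonged heating and delivers the saturated chain directly.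
   - Hydroboration of 2-methylbut-3-en-2-ol with 9-BBN (2 equiv, THF, rt) should give 9-(3-hydroxy-3-methylbutyl)-9-borabicyclo[3.3.1]nonane F6.
   - B-alkyl Suzuki–Miyaura coupling of F6 with 14 (Pd(OAc)2, SPhos, K3PO4, THF/H2O, 65 °C) should give 5,7-bis(benzyloxy)-3-[2,4-bis(benzyloxy)phenyl]-6-(3-hydroxy-3-methylbutyl)-4H-chromen-4-one F7.
   - Hydrogenolysis of F7 (H2, 10% Pd/C, THF/MeOH) should give 17.

3. Step 8 (vinylic substitution). The phenoxide may attack sulfur instead of the β-carbon, transferring the sulfonyl group to the phenol and returning enolate 9. The fallback sets out from phenol 6 and returns at acid 12; it uses a halide leaving group and brings in ring B afterwards by cross-coupling.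
   - Addition of Br2 to ethyl propiolate (CH2Cl2, 0 °C) should give ethyl (E)-2,3-dibromoacrylate F8.
   - Phenol 6 with K2CO3 in DMF should displace the β-bromide of F8 by addition–elimination to give ethyl (E)-3-[3,5-bis(benzyloxy)-4-bromophenoxy]-2-bromoacrylate F9.
   - Suzuki–Miyaura coupling of F9 at the vinylic bromide with 2,4-bis(benzyloxy)phenylboronic acid (Pd(PPh3)4, K2CO3, dioxane/H2O, 70 °C) should give ethyl (Z)-3-[3,5-bis(benzyloxy)-4-bromophenoxy]-2-[2,4-bis(benzyloxy)phenyl]acrylate F10.
   - Saponification of F10 with LiOH (THF/H2O), then acidification, should give 12.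

**Further compounds**

F1 | step 10 | 2,4-bis(benzyloxy)-3-bromo-6-hydroxybenzaldehyde | O=Cc1c(O)cc(OCc2ccccc2)c(Br)c1OCc1ccccc1
F2 | step 10 | 1-[2,4-bis(benzyloxy)-3-bromo-6-hydroxyphenyl]ethan-1-ol (racemic) | CC(O)c1c(O)cc(OCc2ccccc2)c(Br)c1OCc1ccccc1
F3 | step 10 | 1-[2,4-bis(benzyloxy)-3-bromo-6-hydroxyphenyl]ethan-1-one | CC(=O)c1c(O)cc(OCc2ccccc2)c(Br)c1OCc1ccccc1
F4 | step 10 | (E)-1-[2,4-bis(benzyloxy)-3-bromo-6-hydroxyphenyl]-3-(dimethylamino)prop-2-en-1-one | CN(C)/C=C/C(=O)c1c(O)cc(OCc2ccccc2)c(Br)c1OCc1ccccc1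
F5 | step 10 | 5,7-bis(benzyloxy)-6-bromo-3-iodo-4H-chromen-4-one | Brc1c(OCc2ccccc2)cc2occ(I)c(=O)c2c1OCc1ccccc1
F6 | step 11 | 9-(3-hydroxy-3-methylbutyl)-9-borabicyclo[3.3.1]nonane | CC(C)(O)CCB1C2CCCC1CCC2
F7 | step 11 | 5,7-bis(benzyloxy)-3-[2,4-bis(benzyloxy)phenyl]-6-(3-hydroxy-3-methylbutyl)-4H-chromen-4-one | CC(C)(O)CCc1c(OCc2ccccc2)cc2occ(-c3ccc(OCc4ccccc4)cc3OCc3ccccc3)c(=O)c2c1OCc1ccccc1
F8 | step 8 | ethyl (E)-2,3-dibromoacrylate | CCOC(=O)/C(Br)=C\Br
F9 | step 8 | ethyl (E)-3-[3,5-bis(benzyloxy)-4-bromophenoxy]-2-bromoacrylate | CCOC(=O)/C(Br)=C\Oc1cc(OCc2ccccc2)c(Br)c(OCc2ccccc2)c1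
F10 | step 8 | ethyl (Z)-3-[3,5-bis(benzyloxy)-4-bromophenoxy]-2-[2,4-bis(benzyloxy)phenyl]acrylate | CCOC(=O)/C(=C\Oc1cc(OCc2ccccc2)c(Br)c(OCc2ccccc2)c1)c1ccc(OCc2ccccc2)cc1OCc1ccccc1
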